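**Retrosynthetic overview**

- Xanthoangelol F is cut first at the ring A C1'–C(=O) bond, giving a ring A aryllithium and the Weinreb amide of O-protected p-coumaric acid. It is then cut, as the key disconnection, through the geranyl chain at CH3–C3'' and C1''–C2''.
- The strategy rests on the E-trisubstituted C2''=C3'' alkene of the geranyl chain on C3' of ring A. C3'' carries a methyl group and C2'' carries the benzylic C1'', which lies between the C2' oxygen and the C4' methoxy group. This is the pattern left by syn methylmetalation of a terminal alkyne followed by benzylation.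
- The three pieces for the key step are 6-methylhept-5-en-1-yne (from 6-methylhept-5-en-2-one), trimethylaluminium, and a ring A benzylic chloride (from 2-hydroxy-6-methoxybenzaldehyde).
- No ring is formed; ring A comes intact from the salicylaldehyde and ring B from p-coumaric acid.
- The end game is MOM-directed ortho-lithiation, acylation, and acidic removal of both MOM groups.

Key step: step 5

Remark: the target has no stereocentre; its only stereo-elements are the E alkenes C2''=C3'' and Cα=Cβ, so only alkene geometry has to be controlled.

**Route**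

Step 1
Reactants: 1 6-methylhept-5-en-2-one
Product: 3 6-methylhept-5-en-1-yne, via enol phosphate 2 (not isolated)
Conditions: LiN(i-Pr)2, THF, −78 °C; ClP(O)(OEt)2, −78 °C to rt; then LiN(i-Pr)2 (2.3 equiv), THF, −78 °C to rt; H2O
Reagents that add atoms: none
Why: Kinetic deprotonation of the methyl ketone at CH3 and O-phosphorylation should give the terminal enol phosphate, which undergoes amide-induced β-elimination to the terminal alkyne (Negishi methyl ketone to alkyne conversion) without touching the trisubstituted alkene.

Step 2
Reactants: 4 2-hydroxy-6-methoxybenzaldehyde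
Product: 5 2-methoxy-6-(methoxymethoxy)benzaldehyde
Conditions: MOMCl, i-Pr2NEt, CH2Cl2, 0 °C to rt
Reagents that add atoms: chloromethyl methyl ether, COCCl
Why: O-alkylation of the phenol with MOMCl under amine base (Williamson-type acetal formation) installs the group that later directs ortho-lithiation, and the aldehyde is inert.

Step 3
Reactants: 5 2-methoxy-6-(methoxymethoxy)benzaldehyde
Product: 6 [2-methoxy-6-(methoxymethoxy)phenyl]methanol
Conditions: NaBH4, MeOH, 0 °C
Reagents that add atoms: none
Why: Borohydride reduction of the aryl aldehyde to the benzylic alcohol is chemoselective and leaves the MOM acetal and the methyl ether untouched.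

Step 4
Reactants: 6 [2-methoxy-6-(methoxymethoxy)phenyl]methanol
Product: 8 2-(chloromethyl)-1-methoxy-3-(methoxymethoxy)benzene, via benzylic mesylate 7 (not isolated)
Conditions: MsCl, Et3N, LiCl, THF, 0 °C to rt; used at once without chromatography
Reagents that add atoms: lithium chloride, [Li+].[Cl-]; methanesulfonyl chloride, CS(=O)(=O)Cl (its chloride joins the same chloride pool)
Why: Mesylation under basic, acid-free conditions followed by in-flask nucleophilic displacement of the very labile electron-rich benzylic mesylate by chloride should give the chloride with the MOM ether intact.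

Step 5
Reactants: 3 6-methylhept-5-en-1-yne; 9 trimethylaluminium; 8 2-(chloromethyl)-1-methoxy-3-(methoxymethoxy)benzene
Product: 11 2-[(2E)-3,7-dimethylocta-2,6-dien-1-yl]-1-methoxy-3-(methoxymethoxy)benzene, via alkenylalane 10 (not isolated)
Conditions: AlMe3 (2 equiv), Cp2ZrCl2 (20 mol %), CH2Cl2, 0 °C to rt; volatiles removed in vacuo; then 8, Pd(PPh3)4 (5 mol %), THF, rt
Reagents that add atoms: trimethylaluminium (compound 9), C[Al](C)C
Why: AlMe3 and Cp2ZrCl2 form a methylzirconium–aluminium species that delivers methyl and metal to the same face of the terminal alkyne of 3, methyl to the internal carbon, and zirconium-to-aluminium exchange gives the (E)-alkenylalane 10 (zirconium-catalysed Negishi carboalumination), while the distal trisubstituted C6''=C7'' alkene does not undergo carbometalation. After excess AlMe3 is pumped off so that methyl transfer and Lewis-acid ionisation of 8 are suppressed, zerovalent palladium inserts into the benzylic C–Cl bond, the alkenyl group moves from aluminium to palladium with retention, and reductive elimination forms the C1''–C2'' bond; the closest known reaction type is the palladium-catalysed cross-coupling of alkenylalanes with benzylic halides. No ring is closed and no stereocentre is created, so neither a mode of closure nor stereocentre control applies. The selectivity the step needs is the E geometry of C2''=C3'', which follows from the syn, methyl-internal addition of the carbometalation and from retention in both transmetalation and reductive elimination. Ring A substitution is fixed beforehand because the chloromethyl carbon of 8 is already flanked by both oxygen substituents, and since the allyl unit is assembled as the nucleophile on a benzylic electrophile there is no pathway for the allylic scrambling seen with geranyl halides.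

Step 6
Reactants: 12 p-coumaric acid
Product: 13 (2E)-3-(4-hydroxyphenyl)-N-methoxy-N-methylprop-2-enamide
Conditions: MeNHOMe·HCl, EDC·HCl, HOBt, i-Pr2NEt, DMF, 0 °C to rt
Reagents that add atoms: N,O-dimethylhydroxylamine hydrochloride, CNOC.Cl
Why: Carbodiimide/HOBt amide coupling should acylate the amine far faster than the phenol and leaves the E alkene unchanged.

Step 7
Reactants: 13 (2E)-3-(4-hydroxyphenyl)-N-methoxy-N-methylprop-2-enamide
Product: 14 (2E)-N-methoxy-N-methyl-3-[4-(methoxymethoxy)phenyl]prop-2-enamide
Conditions: MOMCl, i-Pr2NEt, CH2Cl2, 0 °C to rt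
Reagents that add atoms: chloromethyl methyl ether, COCCl
Why: O-alkylation of the phenol with MOMCl masks the only acidic proton before the organolithium step, and the Weinreb amide is inert to these conditions.

Step 8
Reactants: 11 2-[(2E)-3,7-dimethylocta-2,6-dien-1-yl]-1-methoxy-3-(methoxymethoxy)benzene; 14 (2E)-N-methoxy-N-methyl-3-[4-(methoxymethoxy)phenyl]prop-2-enamide
Product: 16 (2E)-1-{3-[(2E)-3,7-dimethylocta-2,6-dien-1-yl]-4-methoxy-2-(methoxymethoxy)phenyl}-3-[4-(methoxymethoxy)phenyl]prop-2-en-1-one, via aryllithium 15 (not isolated)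
Conditions: n-BuLi, TMEDA, Et2O, 0 °C; then 14, THF, −78 to 0 °C; H2O
Reagents that add atoms: none
Why: In this directed ortho metalation the MOM acetal, a stronger director than the methyl ether, guides n-BuLi to its only free ortho C–H (para to OMe, the other ortho position bearing the geranyl group), and the aryllithium adds 1,2 to the Weinreb amide to give a chelated tetrahedral adduct that releases the E enone only on work-up (Weinreb ketone synthesis).

Step 9
Reactants: 16 (2E)-1-{3-[(2E)-3,7-dimethylocta-2,6-dien-1-yl]-4-methoxy-2-(methoxymethoxy)phenyl}-3-[4-(methoxymethoxy)phenyl]prop-2-en-1-one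
Product: 17 xanthoangelol F
Conditions: 3 M aq HCl, MeOH, rt to 45 °C
Reagents that add atoms: none
Why: Acid-catalysed acetal methanolysis should remove both MOM groups, the one ortho to the carbonyl being assisted by chelation, under conditions mild enough for the geranyl alkenes and the 2'-hydroxychalcone.

**Compound list**

1 | 6-methylhept-5-en-2-one | CC(=O)CCC=C(C)C | starting material
2 | diethyl 6-methylhepta-1,5-dien-2-yl phosphate | C=C(CCC=C(C)C)OP(=O)(OCC)OCC | intermediate
3 | 6-methylhept-5-en-1-yne | C#CCCC=C(C)C | intermediate
4 | 2-hydroxy-6-methoxybenzaldehyde | COc1cccc(O)c1C=O | starting material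
5 | 2-methoxy-6-(methoxymethoxy)benzaldehyde | COCOc1cccc(OC)c1C=O | intermediate
6 | [2-methoxy-6-(methoxymethoxy)phenyl]methanol | COCOc1cccc(OC)c1CO | intermediate
7 | [2-methoxy-6-(methoxymethoxy)phenyl]methyl methanesulfonate | COCOc1cccc(OC)c1COS(C)(=O)=O | intermediate
8 | 2-(chloromethyl)-1-methoxy-3-(methoxymethoxy)benzene | COCOc1cccc(OC)c1CCl | intermediate
9 | trimethylaluminium | C[Al](C)C | starting material
10 | [(1E)-2,6-dimethylhepta-1,5-dien-1-yl]dimethylalane | C[Al](C)/C=C(\C)CCC=C(C)C | intermediate
11 | 2-[(2E)-3,7-dimethylocta-2,6-dien-1-yl]-1-methoxy-3-(methoxymethoxy)benzene | COCOc1cccc(OC)c1C/C=C(\C)CCC=C(C)C | intermediate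
12 | p-coumaric acid | O=C(O)/C=C/c1ccc(O)cc1 | starting material
13 | (2E)-3-(4-hydroxyphenyl)-N-methoxy-N-methylprop-2-enamide | CON(C)C(=O)/C=C/c1ccc(O)cc1 | intermediate
14 | (2E)-N-methoxy-N-methyl-3-[4-(methoxymethoxy)phenyl]prop-2-enamide | CON(C)C(=O)/C=C/c1ccc(OCOC)cc1 | intermediate
15 | {3-[(2E)-3,7-dimethylocta-2,6-dien-1-yl]-4-methoxy-2-(methoxymethoxy)phenyl}lithium | [Li]c1ccc(OC)c(C/C=C(\C)CCC=C(C)C)c1OCOC | intermediate
16 | (2E)-1-{3-[(2E)-3,7-dimethylocta-2,6-dien-1-yl]-4-methoxy-2-(methoxymethoxy)phenyl}-3-[4-(methoxymethoxy)phenyl]prop-2-en-1-one | COCOc1ccc(/C=C/C(=O)c2ccc(OC)c(C/C=C(\C)CCC=C(C)C)c2OCOC)cc1 | intermediate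
17 | xanthoangelol F, (2E)-1-{3-[(2E)-3,7-dimethylocta-2,6-dien-1-yl]-2-hydroxy-4-methoxyphenyl}-3-(4-hydroxyphenyl)prop-2-en-1-one | COc1ccc(C(=O)/C=C/c2ccc(O)cc2)c(O)c1C/C=C(\C)CCC=C(C)C | target

**Step count and risks**

Total step count: 9. Longest linear sequence: 6 steps (steps 2, 3, 4, 5, 8, 9, from 2-hydroxy-6-methoxybenzaldehyde).

Steps most likely to fail:

Step 5. The doubly ortho-oxygenated benzylic chloride may be ionised by Lewis-acidic aluminium species, leading to self-alkylation or methyl transfer from aluminium, faster than oxidative addition and alkenyl transfer take place. The fallback reverses the polarity of the coupling and sets out from alkenylalane 10 and chloride 8. Alane 10 is quenched with iodine in THF at −30 to 0 °C, which should give (1E)-1-iodo-2,6-dimethylhepta-1,5-diene F1 with retention of geometry. Chloride 8 is treated with zinc dust and LiCl in THF to give chlorido{[2-methoxy-6-(methoxymethoxy)phenyl]methyl}zinc F2. Negishi coupling of F2 with F1 under Pd(PPh3)4 in THF at rt, with no aluminium present, comes back to the route at 11.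

Step 8. Deprotonation may occur at the benzylic–allylic C1'' methylene instead of the ring C–H ortho to the MOM ether, or the aryllithium may add in conjugate fashion to the enamide. The fallback avoids any organolithium and sets out from 11. Methanolysis of the MOM ether (HCl, MeOH, rt) should give 2-[(2E)-3,7-dimethylocta-2,6-dien-1-yl]-3-methoxyphenol F3. Magnesium-mediated ortho-formylation (MgCl2, Et3N, paraformaldehyde, MeCN, reflux) at the only free ortho position gives 3-[(2E)-3,7-dimethylocta-2,6-dien-1-yl]-2-hydroxy-4-methoxybenzaldehyde F4. Excess MeMgBr in THF at 0 °C gives racemic 1-{3-[(2E)-3,7-dimethylocta-2,6-dien-1-yl]-2-hydroxy-4-methoxyphenyl}ethan-1-ol F5, whose new stereocentre is destroyed on MnO2 oxidation in CH2Cl2 to 1-{3-[(2E)-3,7-dimethylocta-2,6-dien-1-yl]-2-hydroxy-4-methoxyphenyl}ethan-1-one F6. Claisen–Schmidt condensation of F6 with 4-hydroxybenzaldehyde (KOH, EtOH–H2O, rt to 50 °C) comes back to the route at 17.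

Step 9. While the slower ring B MOM ether is being cleaved, the freed 2'-hydroxyl may cyclise under acid onto the C2''=C3'' alkene (chroman formation) or onto the enone (flavanone formation). The fallback moves the acid step to a stage where no chalcone exists and sets out from aryllithium 15. Quenching 15 with N-methoxy-N-methylacetamide should give 1-{3-[(2E)-3,7-dimethylocta-2,6-dien-1-yl]-4-methoxy-2-(methoxymethoxy)phenyl}ethan-1-one F7. Its single, carbonyl-activated MOM group is removed with dilute HCl in MeOH at rt to give the hydroxy ketone 1-{3-[(2E)-3,7-dimethylocta-2,6-dien-1-yl]-2-hydroxy-4-methoxyphenyl}ethan-1-one F6. Base-mediated Claisen–Schmidt condensation with 4-hydroxybenzaldehyde (KOH, EtOH–H2O) then comes back to the route at 17, so the last step runs in base.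

**Further compounds**

F1 | step 5 | (1E)-1-iodo-2,6-dimethylhepta-1,5-diene | I/C=C(\C)CCC=C(C)C
F2 | step 5 | chlorido{[2-methoxy-6-(methoxymethoxy)phenyl]methyl}zinc | COCOc1cccc(OC)c1C[Zn]Cl
F3 | step 8 | 2-[(2E)-3,7-dimethylocta-2,6-dien-1-yl]-3-methoxyphenol | COc1cccc(O)c1C/C=C(\C)CCC=C(C)C
F4 | step 8 | 3-[(2E)-3,7-dimethylocta-2,6-dien-1-yl]-2-hydroxy-4-methoxybenzaldehyde | COc1ccc(C=O)c(O)c1C/C=C(\C)CCC=C(C)C
F5 | step 8 | 1-{3-[(2E)-3,7-dimethylocta-2,6-dien-1-yl]-2-hydroxy-4-methoxyphenyl}ethan-1-ol (racemic) | COc1ccc(C(C)O)c(O)c1C/C=C(\C)CCC=C(C)C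
F6 | step 8 | 1-{3-[(2E)-3,7-dimethylocta-2,6-dien-1-yl]-2-hydroxy-4-methoxyphenyl}ethan-1-one | COc1ccc(C(C)=O)c(O)c1C/C=C(\C)CCC=C(C)C
F7 | step 9 | 1-{3-[(2E)-3,7-dimethylocta-2,6-dien-1-yl]-4-methoxy-2-(methoxymethoxy)phenyl}ethan-1-one | COCOc1c(C(C)=O)ccc(OC)c1C/C=C(\C)CCC=C(C)C
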